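**Assumption:** the target SMILES has no stereocentres and no stereogenic double bonds (all three alkenes are gem-dimethyl), so artelasticin is achiral and no stereocontrol is needed.

## Retrosynthetic overview

1. Artelasticin ⇐ global MOM removal from its 5,7,2',4'-tetra-MOM ether.
2. Tetra-MOM flavone ⇐ Rh(III) formyl C–H activation/oxidative annulation of a diprenyl salicylaldehyde (A ring) with an aryl prenyl alkyne (B ring plus C2, C3 and the 3-prenyl). This forms C4–C3 and O1–C2.
3. Salicylaldehyde ⇐ 1,3,5-tris(MOMO)benzene by three directed ortho-metalations (prenyl, prenyl, CHO) and chelation-controlled mono-MOM removal. The phloroglucinol core ⇐ resorcinol by Ir-catalysed meta C–H borylation/oxidation.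
4. Aryl prenyl alkyne ⇐ 4-iodoresorcinol bis-MOM ether by Sonogashira coupling, desilylation and Cu-catalysed prenylation of the terminal alkyne.
5. Ring order: both benzene rings come intact from resorcinol; the γ-pyranone (C ring) is the only ring built, in the penultimate step.

## Route

**Step 1**
Reactants: 1, resorcinol
Product: 2, 1,3-bis(methoxymethoxy)benzene
Conditions: MOMCl, i-Pr2NEt, CH2Cl2, 0 °C→rt
Reagents that add atoms: chloromethyl methyl ether, COCCl
Why: Double phenol O-alkylation (MOM protection) gives acetal ethers that later serve as ortho-metalation directors.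

**Step 2**
Reactants: 2, 1,3-bis(methoxymethoxy)benzene
Product: 3, 3,5-bis(methoxymethoxy)phenol
Conditions: [Ir(cod)OMe]2 (1 mol %), dtbpy (2 mol %), B2pin2, THF, 80 °C; then 30% H2O2, aq NaOH, 0 °C→rt
Reagents that add atoms: hydrogen peroxide, OO (supplies the new phenolic O); B2pin2, CC1(C)OB(OC1(C)C)B1OC(C)(C)C(C)(C)O1 (boron is installed and then removed)
Why: Sterically controlled Ir-catalysed aromatic C–H borylation hits only C5, the one C–H with no ortho substituent, and boronate oxidation then gives the phloroglucinol pattern.

**Step 3**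
Reactants: 3, 3,5-bis(methoxymethoxy)phenol
Product: 4, 1,3,5-tris(methoxymethoxy)benzene
Conditions: NaH, MOMCl, DMF, 0 °C→rt
Reagents that add atoms: chloromethyl methyl ether, COCCl
Why: Phenoxide O-alkylation (MOM protection) gives a C3-symmetric arene in which every ring C–H lies between two directing groups.

**Step 4**
Reactants: 4, 1,3,5-tris(methoxymethoxy)benzene; 5, prenyl bromide
Product: 6, 1,3,5-tris(methoxymethoxy)-2-(3-methylbut-2-en-1-yl)benzene
Conditions: n-BuLi, TMEDA, THF, 0 °C; CuBr·SMe2, −40 °C; 5, −40 °C→rt
Reagents that add atoms: prenyl bromide (5), CC(C)=CCBr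
Why: Directed ortho-metalation between two OMOM groups, then Cu-mediated SN2 allylation at the primary carbon of prenyl bromide, gives the linear prenyl group.

**Step 5**
Reactants: 6, mono-prenyl arene; 5, prenyl bromide
Product: 7, 1,3,5-tris(methoxymethoxy)-2,4-bis(3-methylbut-2-en-1-yl)benzene
Conditions: n-BuLi, TMEDA, THF, −20→0 °C; CuBr·SMe2, −40 °C; 5, −40 °C→rt
Reagents that add atoms: prenyl bromide (5), CC(C)=CCBr
Why: A second directed ortho-metalation/Cu-mediated allylation; the two remaining ring C–H are symmetry-equivalent and each sits between two OMOM groups, so only one product can form.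

**Step 6**
Reactants: 7, diprenyl arene
Product: 8, 2,4,6-tris(methoxymethoxy)-3,5-bis(3-methylbut-2-en-1-yl)benzaldehyde
Conditions: s-BuLi, TMEDA, THF, −78→−30 °C; DMF; aq NH4Cl
Reagents that add atoms: N,N-dimethylformamide, CN(C)C=O (supplies CHO)
Why: Directed ortho-metalation of the last ring C–H (doubly OMOM-activated, kept cold to outrun benzylic/allylic deprotonation) followed by formylation with DMF.

**Step 7**
Reactants: 8, tris-MOM aldehyde
Product: 9, 2-hydroxy-4,6-bis(methoxymethoxy)-3,5-bis(3-methylbut-2-en-1-yl)benzaldehyde
Conditions: MgBr2·OEt2 (1.5 equiv), Et2O–PhMe, 0 °C→rt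
Reagents that add atoms: none
Why: Chelation-controlled Lewis-acid acetal cleavage: Mg bridges the formyl O and one ortho OMOM, bromide removes that MOM, and the resulting Mg phenoxide–aldehyde chelate blocks a second cleavage, while the non-chelating 4-OMOM is untouched.

**Step 8**
Reactants: 1, resorcinol
Product: 10, 4-iodobenzene-1,3-diol
Conditions: ICl (1.0 equiv), Et2O, 0 °C→rt; aq Na2SO3
Reagents that add atoms: iodine monochloride, ClI
Why: Electrophilic aromatic iodination at C4 (para to one OH, ortho to the other) under non-basic conditions.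

**Step 9**
Reactants: 10, 4-iodobenzene-1,3-diol
Product: 11, 1-iodo-2,4-bis(methoxymethoxy)benzene
Conditions: MOMCl, i-Pr2NEt, CH2Cl2, 0 °C→rt
Reagents that add atoms: chloromethyl methyl ether, COCCl
Why: MOM protection of both phenols; the aryl iodide is inert to these conditions.

**Step 10**
Reactants: 11, aryl iodide; 12, ethynyltrimethylsilane
Product: 13, {[2,4-bis(methoxymethoxy)phenyl]ethynyl}trimethylsilane
Conditions: PdCl2(PPh3)2 (2 mol %), CuI (4 mol %), Et3N–THF, 50 °C
Reagents that add atoms: ethynyltrimethylsilane (12), C#C[Si](C)(C)C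
Why: Sonogashira coupling of an aryl iodide with a terminal alkyne; MOM ethers are stable to amine base.

**Step 11**
Reactants: 13, silyl alkyne
Product: 14, 1-ethynyl-2,4-bis(methoxymethoxy)benzene
Conditions: K2CO3, MeOH, rt
Reagents that add atoms: none
Why: Base-mediated protiodesilylation of the alkynyl–Si bond.

**Step 12**
Reactants: 14, terminal alkyne; 5, prenyl bromide
Product: 15, 2,4-bis(methoxymethoxy)-1-(5-methylhex-4-en-1-yn-1-yl)benzene
Conditions: CuI (10 mol %), K2CO3, NaI, DMF, rt, Ar
Reagents that add atoms: prenyl bromide (5), CC(C)=CCBr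
Why: Cu(I)-catalysed alkynyl–allyl coupling, in which the copper acetylide attacks the unhindered primary carbon of prenyl halide, gives the skipped (1,4-)enyne under base too mild to isomerise it.

**Step 13**
Reactants: 9, diprenyl salicylaldehyde; 15, aryl prenyl alkyne (1.3 equiv)
Product: 16, 2-[2,4-bis(methoxymethoxy)phenyl]-5,7-bis(methoxymethoxy)-3,6,8-tris(3-methylbut-2-en-1-yl)-4H-chromen-4-one
Conditions: [Cp*RhCl2]2 (2.5 mol %), Cu(OAc)2·H2O (2.2 equiv), NaOAc (0.5 equiv), o-xylene, 110 °C, N2
Reagents that add atoms: none (both partners are numbered reactants; two H are removed by Cu(II))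
Why: Proposed new method: Cp*Rh(III) acetate binds the phenoxide of 9 and cleaves the adjacent formyl C–H by concerted metalation–deprotonation to a five-membered aroyl-rhodacycle, alkyne 15 inserts into the Rh–acyl bond with the acyl carbon going to the prenyl-bearing alkyne carbon and Rh to the aryl-bearing carbon (benzylic Rh–C stabilisation, reinforced by chelation of the 2'-OMOM oxygen), and C–O reductive elimination from the seven-membered oxa-rhodacycle closes the pyranone with aryl at C2 and prenyl at C3 while Cu(II) re-oxidises Rh(I); the closest known reaction is the Rh-catalysed oxidative annulation of simple salicylaldehydes with internal alkynes to 2,3-disubstituted chromones, which to my knowledge has not been shown with a skipped enyne carrying a free trisubstituted olefin and a doubly activated propargylic/allylic CH2, nor with a fully substituted tri-oxygenated salicylaldehyde; no stereocentre is formed.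

**Step 14**
Reactants: 16, tetra-MOM flavone
Product: 17, artelasticin
Conditions: 3 M aq HCl–MeOH–THF (1:4:1), 40 °C, monitored and stopped at full conversion
Reagents that add atoms: none
Why: Acid-catalysed acetal hydrolysis removes all four aryl MOM ethers (the peri 5-OMOM goes first), and the temperature is kept low so the prenyl olefins are not protonated; no stereocentre is present.

## Compound list

1 | resorcinol (benzene-1,3-diol) | Oc1cccc(O)c1 | starting material
2 | 1,3-bis(methoxymethoxy)benzene | COCOc1cccc(OCOC)c1 | intermediate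
3 | 3,5-bis(methoxymethoxy)phenol | COCOc1cc(O)cc(OCOC)c1 | intermediate
4 | 1,3,5-tris(methoxymethoxy)benzene | COCOc1cc(OCOC)cc(OCOC)c1 | intermediate
5 | prenyl bromide (1-bromo-3-methylbut-2-ene) | CC(C)=CCBr | starting material
6 | 1,3,5-tris(methoxymethoxy)-2-(3-methylbut-2-en-1-yl)benzene | COCOc1cc(OCOC)c(CC=C(C)C)c(OCOC)c1 | intermediate
7 | 1,3,5-tris(methoxymethoxy)-2,4-bis(3-methylbut-2-en-1-yl)benzene | COCOc1cc(OCOC)c(CC=C(C)C)c(OCOC)c1CC=C(C)C | intermediate
8 | 2,4,6-tris(methoxymethoxy)-3,5-bis(3-methylbut-2-en-1-yl)benzaldehyde | O=Cc1c(OCOC)c(CC=C(C)C)c(OCOC)c(CC=C(C)C)c1OCOC | intermediate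
9 | 2-hydroxy-4,6-bis(methoxymethoxy)-3,5-bis(3-methylbut-2-en-1-yl)benzaldehyde | O=Cc1c(O)c(CC=C(C)C)c(OCOC)c(CC=C(C)C)c1OCOC | intermediate
10 | 4-iodobenzene-1,3-diol | Oc1ccc(I)c(O)c1 | intermediate
11 | 1-iodo-2,4-bis(methoxymethoxy)benzene | COCOc1ccc(I)c(OCOC)c1 | intermediate
12 | ethynyltrimethylsilane | C#C[Si](C)(C)C | starting material
13 | {[2,4-bis(methoxymethoxy)phenyl]ethynyl}trimethylsilane | COCOc1ccc(C#C[Si](C)(C)C)c(OCOC)c1 | intermediate
14 | 1-ethynyl-2,4-bis(methoxymethoxy)benzene | C#Cc1ccc(OCOC)cc1OCOC | intermediate
15 | 2,4-bis(methoxymethoxy)-1-(5-methylhex-4-en-1-yn-1-yl)benzene | CC(C)=CCC#Cc1ccc(OCOC)cc1OCOC | intermediate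
16 | 2-[2,4-bis(methoxymethoxy)phenyl]-5,7-bis(methoxymethoxy)-3,6,8-tris(3-methylbut-2-en-1-yl)-4H-chromen-4-one | CC(C)=CCc1c(OCOC)c(CC=C(C)C)c2oc(-c3ccc(OCOC)cc3OCOC)c(CC=C(C)C)c(=O)c2c1OCOC | intermediate
17 | artelasticin | CC(C)=CCc1c(O)c(CC=C(C)C)c2oc(-c3ccc(O)cc3O)c(CC=C(C)C)c(=O)c2c1O | target

## Summary

Total step count: 14.
Longest linear sequence: 9 (steps 1–7, 13, 14); the B-ring branch (steps 8–12) is 5 steps.

Three steps most likely to fail:

1. **Step 13 (proposed new Rh annulation).** Risks are decarbonylation of the aroyl-rhodium, isomerisation of the skipped enyne, or eroded regioselectivity. Fallback (known chemistry, Baker–Venkataraman approach):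
   - lithiate 7 as in step 6, add 5-methylhex-4-enal and oxidise (Dess–Martin) to the aryl 4-methylpent-3-enyl ketone;
   - remove one ortho MOM with MgBr2 and esterify the phenol (EDC, DMAP) with 2,4-bis(methoxymethoxy)benzoic acid, made from 11 by I/Mg exchange and CO2;
   - Baker–Venkataraman acyl transfer (LiHMDS), then cyclodehydration (AcOH/NaOAc) to 16.

2. **Step 14 (global MOM removal).** The risk is acid-promoted cyclisation of the 5- or 7-OH onto the 6- or 8-prenyl group (2,2-dimethylchromans), or incomplete cleavage. Fallback: build both fragments with SEM ethers in place of MOM (same metalation, MgBr2 and Rh chemistry) and unmask at the end with fluoride (TBAF, DMPU–THF, 60 °C), avoiding acid.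

3. **Step 6 (third metalation with two prenyl groups present).** The risk is lateral lithiation at the benzylic/allylic CH2 groups instead of the last ring C–H. Fallback: formylate 4 first (metalation/DMF, no prenyl present), dibrominate the two remaining ring positions with NBS, then install both prenyl groups by double Pd-catalysed linear-selective Suzuki–Miyaura coupling with prenylboronic acid pinacol ester to reach 8. No organolithium is then used once prenyl groups are present.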